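A direct plan would join the two resorcinol building blocks by Perkin condensation in Ac2O to the 3-arylcoumarin triacetate A1, reduce it with LiAlH4 to the (Z)-2,3-diarylallyl alcohol A2, and close A2 with a chiral phosphoric acid, through the isoflav-3-ene, to (6aR,11aR)-3,9-dihydroxypterocarpan A3.
It would then make the bis(prenyl ether) A4, rearrange both ethers by aromatic Claisen reaction to the 2,8-bis(1,1-dimethylallyl)pterocarpan A5, and open the dihydrofuran ring with Et3SiH/TFA.
Weakest would be the acid cascade that sets C6a (the later C3): the only stereocentre that survives would depend on an enantioselective proton transfer to an achiral, unprotected isoflavene, a control element without close precedent.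
Next would be the double Claisen rearrangement at 190 °C: each allyl group could go to either ortho carbon (C2/C8, or C4/C10 between two oxygens), and ortho-(1,1-dimethylallyl)phenols are prone to abnormal Claisen rearrangement and ring closure at that temperature, so both quaternary carbons would be left to chance.
Least welcome on late material would be the final ionic hydrogenation: TFA would create a benzylic cation next to the stereocentre (loss of H-6a gives the achiral isoflavene) beside two acid-labile ortho-(1,1-dimethylallyl)phenols.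
The plan would also spend steps on a furan ring that is closed only to be cut and on acetates that are put on only to be removed.

**Plan of the new route** (isoflavan numbering: ring A = C4a–C8a, ring B = C1′–C6′, ring C = O1/C2/C3/C4/C4a/C8a)
The retrosynthesis cuts O1–C2 (last ring closure), then C2–C3 (one-carbon homologation of a C3–B bond), then C3–C1′ and C4–C4a together (conjunctive cross-coupling across vinylboron), and finally the two aryl–C(CH3)2 bonds back to C–Br.
The feature that allows this: C3 and C4 form an ethane unit that carries ring B and ring A on neighbouring carbons, and both rings are the same 2,4-dioxygenated 5-(1,1-dimethylallyl)phenyl unit (C4a/C8a/C7/C6 of ring A match C1′/C2′/C4′/C5′ of ring B). One 4,6-dibromoresorcinol therefore gives both the nucleophile (ring B on boron, migrating to C3) and the electrophile (ring A bromide, delivered to C4 by palladium).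
Rings A and B are bought; ring C is the only ring made and closes last; no coumarin, isoflavene or pterocarpan occurs.
The weak steps do not arise: C3 is set in the open chain by a catalyst-controlled 1,2-boronate shift of a known type and carried on with retention; each 1,1-dimethylallyl group replaces a bromine atom, so there is no ortho/ortho choice and no thermal rearrangement; the last step is a buffered fluoride desilylation without strong acid, cation or reductant.

Key step: step 6

Assumption: the (Sp,Sp) ligand is taken to deliver the (R)-boronate 18; should the sense of induction be the opposite, the (Rp,Rp) ligand would be used with nothing else changed.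

Step 1
Reactants: 1 3-methylbut-2-en-1-ol; 2 diethyl chlorophosphate
Product: 3 diethyl 3-methylbut-2-en-1-yl phosphate
Conditions: pyridine (2 equiv), CH2Cl2, 0 → 23 °C
Reagents that add atoms: diethyl chlorophosphate 2, CCOP(=O)(Cl)OCC
Why: O-Phosphorylation of the primary allylic alcohol gives the allylic phosphate that the later SN2′ substitutions need as leaving group; no stereocentre is involved.

Step 2
Reactants: 4 4,6-dibromobenzene-1,3-diol; 5 chloromethyl methyl ether
Product: 6 1,5-dibromo-2,4-bis(methoxymethoxy)benzene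
Conditions: MOMCl (2.5 equiv), i-Pr2NEt (3 equiv), CH2Cl2, 0 → 23 °C
Reagents that add atoms: chloromethyl methyl ether 5, COCCl
Why: Williamson-type O-alkylation of both phenols gives acetals that stabilise an ortho aryllithium by chelation and survive the organometallic, palladium and alkaline peroxide steps.

Step 3
Reactants: 6 1,5-dibromo-2,4-bis(methoxymethoxy)benzene; 3 diethyl 3-methylbut-2-en-1-yl phosphate
Product: 9 1-bromo-2,4-bis(methoxymethoxy)-5-(2-methylbut-3-en-2-yl)benzene (ring A bromide), via aryllithium 7 (not isolated), via diethyl(aryl)aluminium 8 (not isolated)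
Conditions: n-BuLi (1.0 equiv), THF, −78 °C; Et2AlCl (1.05 equiv), −78 → −30 °C; 3 (1.2 equiv), chloro[1,3-bis(2,4,6-trimethylphenyl)imidazolidin-2-ylidene]copper (5 mol %), −30 → 23 °C
Reagents that add atoms: diethyl 3-methylbut-2-en-1-yl phosphate 3, CC(C)=CCOP(=O)(OCC)OCC
Why: A single bromine–lithium exchange on the C2v-symmetric dibromide (a second exchange on the electron-rich aryllithium is much slower), transmetalation to aluminium and carbene–copper-catalysed SN2′ allylic substitution of the γ,γ-disubstituted allylic phosphate, in which the aryl group is delivered to the disubstituted terminus and reductive elimination from the trivalent copper σ-allyl outruns allyl isomerisation, should put the 1,1-dimethylallyl group exactly on the former C–Br carbon, so that no regiochemical question arises on the ring.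

Step 4
Reactants: 4 4,6-dibromobenzene-1,3-diol; 10 chlorotriisopropylsilane
Product: 11 1,5-dibromo-2,4-bis(triisopropylsilyloxy)benzene
Conditions: TIPSCl (2.4 equiv), imidazole (5 equiv), DMF, 40 °C
Reagents that add atoms: chlorotriisopropylsilane 10, CC(C)[Si](Cl)(C(C)C)C(C)C
Why: Silylation of both phenols with the bulky silyl chloride gives aryl silyl ethers that resist the anionic O-to-C silyl shift at −78 °C, are stable to the mild acid that later frees ring A, and fall to fluoride at the end.

Step 5
Reactants: 11 1,5-dibromo-2,4-bis(triisopropylsilyloxy)benzene; 3 diethyl 3-methylbut-2-en-1-yl phosphate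
Product: 14 1-bromo-5-(2-methylbut-3-en-2-yl)-2,4-bis(triisopropylsilyloxy)benzene (ring B bromide), via aryllithium 12 (not isolated), via diethyl(aryl)aluminium 13 (not isolated)
Conditions: n-BuLi (1.0 equiv), THF, −78 °C; Et2AlCl (1.05 equiv), −78 → −30 °C; 3 (1.2 equiv), chloro[1,3-bis(2,4,6-trimethylphenyl)imidazolidin-2-ylidene]copper (5 mol %), −30 → 23 °C
Reagents that add atoms: diethyl 3-methylbut-2-en-1-yl phosphate 3, CC(C)=CCOP(=O)(OCC)OCC
Why: The same single bromine–lithium exchange, aluminium transmetalation and copper-catalysed SN2′ allylic substitution as in step 3, the aryllithium being trapped by Et2AlCl at −78 °C before any silyl migration can occur.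

Step 6
Reactants: 14 1-bromo-5-(2-methylbut-3-en-2-yl)-2,4-bis(triisopropylsilyloxy)benzene; 15 4,4,5,5-tetramethyl-2-vinyl-1,3,2-dioxaborolane; 9 1-bromo-2,4-bis(methoxymethoxy)-5-(2-methylbut-3-en-2-yl)benzene
Product: 18 2-{(1R)-2-[2,4-bis(methoxymethoxy)-5-(2-methylbut-3-en-2-yl)phenyl]-1-[5-(2-methylbut-3-en-2-yl)-2,4-bis(triisopropylsilyloxy)phenyl]ethyl}-4,4,5,5-tetramethyl-1,3,2-dioxaborolane, via aryllithium 16 (not isolated), via lithium vinylborate complex 17 (not isolated)
Conditions: t-BuLi (2.0 equiv), Et2O, −78 °C; 15 (1.0 equiv), −78 → 23 °C; solvent exchange to THF; 9 (1.0 equiv), NaOTf (2 equiv), Pd(OAc)2 (3 mol %), (Sp,Sp)-1,1′-bis[bis(3,5-dimethylphenyl)phosphino]-2,2′-bis[(R)-α-(dimethylamino)benzyl]ferrocene (MandyPhos type, 3.6 mol %), 60 °C, 18 h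
Reagents that add atoms: 4,4,5,5-tetramethyl-2-vinyl-1,3,2-dioxaborolane 15, C=CB1OC(C)(C)C(C)(C)O1
Why: Bromine–lithium exchange of 14 and addition of aryllithium 16 to the boron of 15 give the four-coordinate vinylborate 17; zerovalent palladium inserts into the C–Br bond of 9, the cationic aryl–palladium (bromide is taken up by NaOTf) binds the vinyl group of 17, and this π-activation triggers an anti 1,2-shift of ring B from boron to the boron-bearing carbon (the later C3) while palladium bonds to the terminal carbon (the later C4), after which C4–C4a reductive elimination releases 18. The closest known reaction type is the palladium-catalysed enantioselective conjunctive cross-coupling of aryl(vinyl)boron ate complexes with aryl triflates or halides under ferrocenyl bisphosphine ligands of this family. No ring is closed; the step forms the C3–C1′ and C4–C4a bonds and leaves boron on C3. The single stereocentre C3 is controlled by the chiral bisphosphine, which selects the alkene face bound by palladium, ring B arriving on the opposite face. The step needs conjunctive coupling to win over direct aryl transfer from boron to palladium, β-hydride elimination and Heck arylation of the 1,1-dimethylallyl vinyl groups; the wide-bite-angle ligand disfavours the first two, and the anionic borate alkene is far more nucleophilic than the vinyl groups, which are shielded by their quaternary carbons.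

Step 7
Reactants: 18 secondary boronic ester from step 6; 19 bromochloromethane; 20 hydrogen peroxide
Product: 22 (2R)-3-[2,4-bis(methoxymethoxy)-5-(2-methylbut-3-en-2-yl)phenyl]-2-[5-(2-methylbut-3-en-2-yl)-2,4-bis(triisopropylsilyloxy)phenyl]propan-1-ol, via primary pinacol boronate 21 (not isolated)
Conditions: BrCH2Cl (3 equiv), n-BuLi (2.5 equiv), THF, −78 → 23 °C; then 2 M NaOH, 30% H2O2, 0 °C, 1 h
Reagents that add atoms: bromochloromethane 19, ClCBr; hydrogen peroxide 20, OO
Why: Matteson homologation, in which chloromethyllithium made in the presence of 18 adds to boron and the secondary benzylic carbon migrates to CH2 with loss of chloride and with retention of configuration, so that C3 is carried over unchanged and the new CH2 becomes C2, followed by alkaline peroxide oxidation of the primary C–B bond to C–OH.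

Step 8
Reactants: 22 primary alcohol from step 7
Product: 23 4-{(2R)-3-hydroxy-2-[5-(2-methylbut-3-en-2-yl)-2,4-bis(triisopropylsilyloxy)phenyl]propyl}-6-(2-methylbut-3-en-2-yl)benzene-1,3-diol
Conditions: p-TsOH·H2O (0.2 equiv), MeOH/THF 3:1, 40 °C
Reagents that add atoms: none
Why: Acid-catalysed acetal exchange with methanol removes both methoxymethyl groups of ring A as dimethoxymethane while the aryl triisopropylsilyl ethers of ring B stay, so that only ring A carries free phenols; methanol-levelled acid at 40 °C should not protonate the monosubstituted alkenes, and no cation can form next to C3.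

Step 9
Reactants: 23 triol from step 8
Product: 24 (3R)-6-(2-methylbut-3-en-2-yl)-3-[5-(2-methylbut-3-en-2-yl)-2,4-bis(triisopropylsilyloxy)phenyl]chroman-7-ol
Conditions: PPh3 (1.5 equiv), DIAD (1.5 equiv), THF (0.01 M), 0 → 23 °C
Reagents that add atoms: none
Why: Intramolecular Mitsunobu etherification closes ring C by a 6-exo-tet attack of the phenol oxygen O1 on the activated primary carbon C2; the hindered O7–H cannot reach C2, the ring B oxygens are silylated so that the competing five-membered closure through O2′ is excluded, and C3 is not a reacting centre.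

Step 10
Reactants: 24 bis(silyl ether) from step 9
Product: 25 Manuifolin E, (3R)-3-[2,4-dihydroxy-5-(2-methylbut-3-en-2-yl)phenyl]-6-(2-methylbut-3-en-2-yl)chroman-7-ol
Conditions: Bu4NF (2.5 equiv), AcOH (2.5 equiv), THF, 0 → 23 °C, argon
Reagents that add atoms: none
Why: Fluoride cleaves both aryl silyl ethers through Si–F bond formation, buffered by acetic acid so that the electron-rich resorcinols are not held as phenoxides; the conditions contain no strong acid, cation or reductant and leave the 1,1-dimethylallyl groups and C3 untouched.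

**Compound list**
1 | 3-methylbut-2-en-1-ol (prenol) | CC(C)=CCO | starting material
2 | diethyl chlorophosphate | CCOP(=O)(Cl)OCC | starting material
3 | diethyl 3-methylbut-2-en-1-yl phosphate | CC(C)=CCOP(=O)(OCC)OCC | intermediate
4 | 4,6-dibromobenzene-1,3-diol | Oc1cc(O)c(Br)cc1Br | starting material
5 | chloromethyl methyl ether | COCCl | starting material
6 | 1,5-dibromo-2,4-bis(methoxymethoxy)benzene | COCOc1cc(OCOC)c(Br)cc1Br | intermediate
7 | [5-bromo-2,4-bis(methoxymethoxy)phenyl]lithium (not isolated) | [Li]c1cc(Br)c(OCOC)cc1OCOC | intermediate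
8 | [5-bromo-2,4-bis(methoxymethoxy)phenyl]diethylaluminium (not isolated) | CC[Al](CC)c1cc(Br)c(OCOC)cc1OCOC | intermediate
9 | 1-bromo-2,4-bis(methoxymethoxy)-5-(2-methylbut-3-en-2-yl)benzene (ring A bromide) | C=CC(C)(C)c1cc(Br)c(OCOC)cc1OCOC | intermediate
10 | chlorotriisopropylsilane | CC(C)[Si](Cl)(C(C)C)C(C)C | starting material
11 | 1,5-dibromo-2,4-bis(triisopropylsilyloxy)benzene | CC(C)[Si](Oc1cc(O[Si](C(C)C)(C(C)C)C(C)C)c(Br)cc1Br)(C(C)C)C(C)C | intermediate
12 | [5-bromo-2,4-bis(triisopropylsilyloxy)phenyl]lithium (not isolated) | [Li]c1cc(Br)c(O[Si](C(C)C)(C(C)C)C(C)C)cc1O[Si](C(C)C)(C(C)C)C(C)C | intermediate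
13 | [5-bromo-2,4-bis(triisopropylsilyloxy)phenyl]diethylaluminium (not isolated) | CC[Al](CC)c1cc(Br)c(O[Si](C(C)C)(C(C)C)C(C)C)cc1O[Si](C(C)C)(C(C)C)C(C)C | intermediate
14 | 1-bromo-5-(2-methylbut-3-en-2-yl)-2,4-bis(triisopropylsilyloxy)benzene (ring B bromide) | C=CC(C)(C)c1cc(Br)c(O[Si](C(C)C)(C(C)C)C(C)C)cc1O[Si](C(C)C)(C(C)C)C(C)C | intermediate
15 | 4,4,5,5-tetramethyl-2-vinyl-1,3,2-dioxaborolane | C=CB1OC(C)(C)C(C)(C)O1 | starting material
16 | [5-(2-methylbut-3-en-2-yl)-2,4-bis(triisopropylsilyloxy)phenyl]lithium (not isolated) | [Li]c1cc(C(C)(C)C=C)c(O[Si](C(C)C)(C(C)C)C(C)C)cc1O[Si](C(C)C)(C(C)C)C(C)C | intermediate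
17 | lithium [5-(2-methylbut-3-en-2-yl)-2,4-bis(triisopropylsilyloxy)phenyl](pinacolato)vinylborate (not isolated) | [Li+].C=C[B-]1(OC(C)(C)C(C)(C)O1)c1cc(C(C)(C)C=C)c(O[Si](C(C)C)(C(C)C)C(C)C)cc1O[Si](C(C)C)(C(C)C)C(C)C | intermediate
18 | 2-{(1R)-2-[2,4-bis(methoxymethoxy)-5-(2-methylbut-3-en-2-yl)phenyl]-1-[5-(2-methylbut-3-en-2-yl)-2,4-bis(triisopropylsilyloxy)phenyl]ethyl}-4,4,5,5-tetramethyl-1,3,2-dioxaborolane | CC1(C)OB(OC1(C)C)[C@H](Cc1cc(C(C)(C)C=C)c(OCOC)cc1OCOC)c1cc(C(C)(C)C=C)c(O[Si](C(C)C)(C(C)C)C(C)C)cc1O[Si](C(C)C)(C(C)C)C(C)C | intermediate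
19 | bromochloromethane | ClCBr | starting material
20 | hydrogen peroxide | OO | starting material
21 | 2-{(2R)-3-[2,4-bis(methoxymethoxy)-5-(2-methylbut-3-en-2-yl)phenyl]-2-[5-(2-methylbut-3-en-2-yl)-2,4-bis(triisopropylsilyloxy)phenyl]propyl}-4,4,5,5-tetramethyl-1,3,2-dioxaborolane (not isolated) | CC1(C)OB(C[C@H](Cc2cc(C(C)(C)C=C)c(OCOC)cc2OCOC)c2cc(C(C)(C)C=C)c(O[Si](C(C)C)(C(C)C)C(C)C)cc2O[Si](C(C)C)(C(C)C)C(C)C)OC1(C)C | intermediate
22 | (2R)-3-[2,4-bis(methoxymethoxy)-5-(2-methylbut-3-en-2-yl)phenyl]-2-[5-(2-methylbut-3-en-2-yl)-2,4-bis(triisopropylsilyloxy)phenyl]propan-1-ol | OC[C@H](Cc1cc(C(C)(C)C=C)c(OCOC)cc1OCOC)c1cc(C(C)(C)C=C)c(O[Si](C(C)C)(C(C)C)C(C)C)cc1O[Si](C(C)C)(C(C)C)C(C)C | intermediate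
23 | 4-{(2R)-3-hydroxy-2-[5-(2-methylbut-3-en-2-yl)-2,4-bis(triisopropylsilyloxy)phenyl]propyl}-6-(2-methylbut-3-en-2-yl)benzene-1,3-diol | OC[C@H](Cc1cc(C(C)(C)C=C)c(O)cc1O)c1cc(C(C)(C)C=C)c(O[Si](C(C)C)(C(C)C)C(C)C)cc1O[Si](C(C)C)(C(C)C)C(C)C | intermediate
24 | (3R)-6-(2-methylbut-3-en-2-yl)-3-[5-(2-methylbut-3-en-2-yl)-2,4-bis(triisopropylsilyloxy)phenyl]chroman-7-ol | C=CC(C)(C)c1cc2c(cc1O)OC[C@@H](c1cc(C(C)(C)C=C)c(O[Si](C(C)C)(C(C)C)C(C)C)cc1O[Si](C(C)C)(C(C)C)C(C)C)C2 | intermediate
25 | Manuifolin E, (3R)-3-[2,4-dihydroxy-5-(2-methylbut-3-en-2-yl)phenyl]-6-(2-methylbut-3-en-2-yl)chroman-7-ol | C=CC(C)(C)c1cc2c(cc1O)OC[C@@H](c1cc(C(C)(C)C=C)c(O)cc1O)C2 | target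

**Step count**
Total step count: 10. Longest linear sequence: 7 steps (steps 2, 3, 6, 7, 8, 9, 10, from 4,6-dibromobenzene-1,3-diol).

**Steps most likely to fail**

Step 6 (key step). What may go wrong:
- slow oxidative addition into the electron-rich, ortho-substituted bromide 9;
- direct transfer of the ring B aryl group from boron to palladium, giving biaryl;
- Heck-type insertion of the 1,1-dimethylallyl vinyl groups;
- poor facial selectivity because both partners are ortho-substituted.

The fallback is a sparteine-mediated lithiation–borylation; it sets out from 9 and 14 and comes back at 18. Bromine–lithium exchange of 9 (n-BuLi, THF, −78 °C) and opening of ethylene oxide (BF3·OEt2) would give 2-[2,4-bis(methoxymethoxy)-5-(2-methylbut-3-en-2-yl)phenyl]ethan-1-ol F1. N,N-Diisopropylcarbamoyl chloride and Et3N would convert it to 2-[2,4-bis(methoxymethoxy)-5-(2-methylbut-3-en-2-yl)phenyl]ethyl N,N-diisopropylcarbamate F2. In parallel, 14 would be lithiated (t-BuLi, −78 °C) and trapped with 2-isopropoxy-4,4,5,5-tetramethyl-1,3,2-dioxaborolane to give the ring B pinacol boronate 4,4,5,5-tetramethyl-2-[5-(2-methylbut-3-en-2-yl)-2,4-bis(triisopropylsilyloxy)phenyl]-1,3,2-dioxaborolane F3. Deprotonation of F2 next to oxygen with s-BuLi/(−)-sparteine (Et2O, −78 °C; at this temperature ring metalation between the two acetal oxygens should be slower), addition of F3 and warming with MgBr2·OEt2 would give 18 by 1,2-shift of ring B with loss of carbamate. Pro-S deprotonation, borylation with retention and migration with inversion predict the (R) product; otherwise the (+)-sparteine surrogate would be used.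

Step 5 (the same applies to step 3). What may go wrong:
- attack at the unsubstituted allyl terminus, giving the linear prenyl isomer;
- transfer of ethyl instead of aryl from aluminium;
- a second bromine–lithium exchange;
- in the silyl series, anionic O-to-C silyl migration before transmetalation.

The fallback is a γ-selective allyl–aryl coupling under divalent palladium; it sets out from 11 and comes back at 14. Exchange with n-BuLi (−78 °C), B(OMe)3 and aqueous work-up would give [5-bromo-2,4-bis(triisopropylsilyloxy)phenyl]boronic acid F4. Coupling with 3-methylbut-2-en-1-yl acetate (Pd(OAc)2, 1,10-phenanthroline, AgSbF6, 1,2-dichloroethane, 60 °C) proceeds by acetate-directed addition of aryl–palladium with aryl at the disubstituted carbon and β-acetoxy elimination. Since no zerovalent palladium intervenes, the C–Br bond should survive. The same sequence from 6 would return at 9.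

Step 8. What may go wrong:
- protonation of a 1,1-dimethylallyl double bond and capture by the freed ortho phenol;
- electrophilic substitution of the liberated resorcinol ring by formaldehyde equivalents;
- partial loss of the silyl ethers.

The fallback replaces acid solvolysis by a protecting-group exchange under aprotic, amine-buffered conditions; it sets out from 22 and comes back at 23. Me3SiOTf with 2,2′-bipyridyl (CH2Cl2, 0 °C) would convert both aryl methoxymethyl ethers and the alcohol into trimethylsilyl ethers, giving the tris(trimethylsilyl) ether (2R)-3-[5-(2-methylbut-3-en-2-yl)-2,4-bis(trimethylsilyloxy)phenyl]-2-[5-(2-methylbut-3-en-2-yl)-2,4-bis(triisopropylsilyloxy)phenyl]-1-(trimethylsilyloxy)propane F5. Brief K2CO3/MeOH at 0 °C would then give 23.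

**Further compounds**
F1 | step 6 | 2-[2,4-bis(methoxymethoxy)-5-(2-methylbut-3-en-2-yl)phenyl]ethan-1-ol | OCCc1cc(C(C)(C)C=C)c(OCOC)cc1OCOC
F2 | step 6 | 2-[2,4-bis(methoxymethoxy)-5-(2-methylbut-3-en-2-yl)phenyl]ethyl N,N-diisopropylcarbamate | CC(C)N(C(C)C)C(=O)OCCc1cc(C(C)(C)C=C)c(OCOC)cc1OCOC
F3 | step 6 | 4,4,5,5-tetramethyl-2-[5-(2-methylbut-3-en-2-yl)-2,4-bis(triisopropylsilyloxy)phenyl]-1,3,2-dioxaborolane | CC1(C)OB(OC1(C)C)c1cc(C(C)(C)C=C)c(O[Si](C(C)C)(C(C)C)C(C)C)cc1O[Si](C(C)C)(C(C)C)C(C)C
F4 | step 5 | [5-bromo-2,4-bis(triisopropylsilyloxy)phenyl]boronic acid | OB(O)c1cc(Br)c(O[Si](C(C)C)(C(C)C)C(C)C)cc1O[Si](C(C)C)(C(C)C)C(C)C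
F5 | step 8 | (2R)-3-[5-(2-methylbut-3-en-2-yl)-2,4-bis(trimethylsilyloxy)phenyl]-2-[5-(2-methylbut-3-en-2-yl)-2,4-bis(triisopropylsilyloxy)phenyl]-1-(trimethylsilyloxy)propane | C[Si](C)(C)OC[C@H](Cc1cc(C(C)(C)C=C)c(O[Si](C)(C)C)cc1O[Si](C)(C)C)c1cc(C(C)(C)C=C)c(O[Si](C(C)C)(C(C)C)C(C)C)cc1O[Si](C(C)C)(C(C)C)C(C)C
A1 | direct plan | 7-acetoxy-3-(2,4-diacetoxyphenyl)-2H-chromen-2-one | CC(=O)Oc1ccc2cc(-c3ccc(OC(C)=O)cc3OC(C)=O)c(=O)oc2c1
A2 | direct plan | (Z)-4-[2-(2,4-dihydroxyphenyl)-3-hydroxyprop-1-en-1-yl]benzene-1,3-diol | OC/C(c1ccc(O)cc1O)=C\c1ccc(O)cc1O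
A3 | direct plan | (6aR,11aR)-3,9-dihydroxypterocarpan | Oc1ccc2c(c1)OC[C@H]3c4ccc(O)cc4O[C@@H]23
A4 | direct plan | (6aR,11aR)-3,9-bis[(3-methylbut-2-en-1-yl)oxy]pterocarpan | CC(C)=CCOc1ccc2c(c1)OC[C@H]3c4ccc(OCC=C(C)C)cc4O[C@@H]23
A5 | direct plan | (6aR,11aR)-2,8-bis(2-methylbut-3-en-2-yl)-3,9-dihydroxypterocarpan | C=CC(C)(C)c1cc2c(cc1O)OC[C@H]3c4cc(C(C)(C)C=C)c(O)cc4O[C@@H]23
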